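The time of reading, 2.0 d, was one of my two times, and the other had to come from the earlier runs.

in all of them: substrate 0.050 M; free catalyst 0.50 mM

| run | reagent | temperature | remark | time |
|---|---|---|---|---|
| Friday's | 0.066 M (fed, over 10 h) | 55 °C | run made earlier; the fed solution adds 0.10 times the starting volume |  |
| Wednesday's | 0.19 M (fed, over 10 h) | 70 °C | run made earlier; the fed solution adds 0.10 times the starting volume |  |
| winter | 0.250 M (fed, over 10 h) | 70 °C | the fed solution adds 0.10 times the starting volume | 2.0 d |
| summer | 0.120 M | 70 °C | everything together at the start, the whole solution of reagent included, so that from the start the volume is larger by 0.10 times the starting volume | 2.0 d |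

- Friday's (time / d: product / %, substrate / %): 0.167: 0.7, 99.2; 0.417: 0, 100.4; 0.833: 3.1, 96.4; 1.25: 5.3, 94.2; 1.67: 6.1, 94.0; 2.00: 9.3, 93.2; 2.50: 9.4, 89.0
- Wednesday's (time / h: product / %, substrate / %): 2.00: 1.3, 98.2; 5.00: 2.1, 96.2; 10.0: 8.0, 91.5; 15.0: 13.3, 90.3; 20.0: 17.0, 83.0; 25.0: 21.9, 79.0; 30.0: 24.3, 73.3

(standard deviation of a reading: 1 percentage point)

- which of the two ends with the higher amount of product, in percent of the substrate charged ("neither" if they lie within 2 percentage points) (winter / summer / neither)
- product at the end, in percent of the substrate charged, winter
- product at the end, in percent of the substrate charged, summer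

- amounts are per litre of the starting volume; all of the dose is in the solution fed

1. Wednesday's run, at 70 °C like the new flasks, showed product at 8.0% after 10.0 h and 24.3% after 30.0 h, which I read as a straight line through the start, although substrate had fallen to 73.3%.

2. That looked like a small fixed stock working at a steady pace, so I treated the catalyst's forms as a steady state and reckoned with the catalyst, whose charge is 1.00% of the substrate's.

3. I defined the turnover time as the time one catalyst takes, on average, to make one product, which is elapsed time times catalyst charged over product made: 1.23 h on Wednesday's last reading.

4. Held against the time of reading, that gave 39.0 turns, each worth 1.00% of the substrate, so my reckoning was 38.9%. It carried Wednesday's reagent level, 0.19 M, and so did not part winter from summer.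

5. The forecast said winter, with 41% (35% to 49%) for winter and 33% (27% to 38%) for summer, judging that “the dependence on reagent looks partly saturated”. My figure lay below its winter value and above its summer value.

6. The simulation gave 43.7% for winter and 38.9% for summer, so winter ended higher, and summer stood above the forecast's range.

    substrate + free catalyst → catalyst intermediate A (k = 1.58 M⁻¹ min⁻¹, Ea = 70.0 kJ mol⁻¹)
    catalyst intermediate A → catalyst intermediate B (k = 0.0929 min⁻¹, Ea = 93.0 kJ mol⁻¹)
    reagent + catalyst intermediate B → catalyst intermediate C (k = 0.480 M⁻¹ min⁻¹, Ea = 80.0 kJ mol⁻¹)
    catalyst intermediate C → free catalyst + product (k = 0.0416 min⁻¹, Ea = 109 kJ mol⁻¹)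
    (constants at 70 °C)

7. Read back, the turnover time was 1.10 h in winter and 1.23 h in summer, against my 1.23 h, and winter's value carried to a reading of the same winter flask at 3.0 d gave 65.5%, where the simulation of that reading stood at 62.8%. In winter near 0.987 d, free catalyst had a half-life of 0.21 h by capture of substrate and catalyst intermediate C one of 0.28 h by release, while substrate's half-life by that capture was 2.3 d, much longer than either. At 1.00 d in winter, the catalyst stood spread over its forms, with catalyst intermediate C at 38.6% and free catalyst at 28.8%.

(The readings were generated by integration from invented constants; scatter was added.)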